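**Retrosynthetic overview**

1. Target 26 ⇐ lactone 23 by exchanging the O8 silyl group for the 3-methylbutanoate and removing the two primary silyl ethers.
2. Key disconnection C11–C12 (with O6–C12): the α-methylene-γ-lactone ring ⇐ macrocyclic homopropargylic alcohol 22 + CO. The enabling feature is the trans O6–C6–C7–C11≡C13 array on the ten-membered ring (free C6 hydroxyl, C7 ethynyl group); one carbon atom is stitched in as C12, C11–C12 formation closes the five-membered ring and the alkyne becomes the C11=C13 methylene.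
3. Ten-membered ring ⇐ C6–C7: intramolecular palladium/zinc umpolung propargylation of the C6 enal by the C7 propargylic mesylate of 20 (sets C6 and C7).
4. Chain 20 ⇐ C1=C10 Horner–Wadsworth–Emmons union of aldehyde 7 (C4=C5 by Wittig) with phosphono lactone 13, a temporary γ-lactone tying O8 to C14, made from Sharpless epoxy alcohol 9 (sets C7 and C8).
5. Ring order: temporary butyrolactone (step 6, opened in step 8) → ten-membered carbocycle (step 14) → α-methylene lactone (step 15).

Key step: step 15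

**Remarks**

- Locants are the germacrane locants of the target: ring C1–C10, lactone α-carbon C11, carbonyl C12, methylene C13, C14 on C10, C15 on C4; O6, O7, O8, O14, O15 are the oxygens on those carbons.
- Both ring alkenes are E by the CIP rules but ring-cis (C9 cis to C2, C3 cis to C6).
- Assumption: compounds 1, 2, 5, 8 and 11 are taken as catalogue chemicals.

**Route**

Step 1
Reactants: 1 ethyl (triphenylphosphoranylidene)acetate; 2 2-(2-iodoethyl)-1,3-dioxolane
Product: 4 ethyl 4-(1,3-dioxolan-2-yl)-2-(triphenylphosphoranylidene)butanoate, via phosphonium iodide 3 (not isolated)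
Conditions: 1 (2.1 equiv), MeCN, reflux
Reagents that add atoms: none
Why: C-alkylation of the stabilised ylide by the primary iodide gives salt 3, which a second equivalent of 1 deprotonates (transylidation) to the α-substituted stabilised ylide; no stereocenter is formed.

Step 2
Reactants: 4 ethyl 4-(1,3-dioxolan-2-yl)-2-(triphenylphosphoranylidene)butanoate; 5 2-[(4-methoxybenzyl)oxy]acetaldehyde
Product: 6 ethyl (2E)-2-[2-(1,3-dioxolan-2-yl)ethyl]-4-[(4-methoxybenzyl)oxy]but-2-enoate
Conditions: CH2Cl2, rt → 40 °C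
Reagents that add atoms: none
Why: Wittig olefination with an α-substituted stabilised ylide should be strongly E-selective (ester trans to the CH2OPMB group), which fixes the C4=C5 geometry of the target with C3 cis to C6.

Step 3
Reactants: 6 ethyl (2E)-2-[2-(1,3-dioxolan-2-yl)ethyl]-4-[(4-methoxybenzyl)oxy]but-2-enoate
Product: 7 ethyl (2E)-4-[(4-methoxybenzyl)oxy]-2-(3-oxopropyl)but-2-enoate
Conditions: 1 M HCl, THF, rt
Reagents that add atoms: water, O
Why: Acid-catalysed acetal hydrolysis frees the C1 aldehyde while the PMB ether and the enoate tolerate dilute acid; the alkene geometry is not touched.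

Step 4
Reactants: 8 (±)-pent-1-en-4-yn-3-ol
Product: 9 (1S)-1-[(2R)-oxiran-2-yl]prop-2-yn-1-ol
Conditions: Ti(OiPr)4 (0.2 equiv), diisopropyl L-(+)-tartrate (0.24 equiv), t-BuOOH (0.45 equiv), 4 Å MS, CH2Cl2, −20 °C, run to about 45 % conversion
Reagents that add atoms: tert-butyl hydroperoxide, CC(C)(C)OO
Why: Sharpless asymmetric epoxidation in kinetic-resolution mode should epoxidise the (R)-enantiomer faster, on the alkene face dictated by the L-(+)-tartrate, to the erythro epoxy alcohol, so the reagent sets C8 and selects C7 while (S)-8 is left behind.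

Step 5
Reactants: 9 (1S)-1-[(2R)-oxiran-2-yl]prop-2-yn-1-ol
Product: 10 (2R)-2-[(1S)-1-[(4-methoxybenzyl)oxy]prop-2-yn-1-yl]oxirane
Conditions: NaH (1.05 equiv), 4-methoxybenzyl chloride, Bu4NI (cat.), THF/DMF, 0 °C
Reagents that add atoms: 4-methoxybenzyl chloride, COc1ccc(CCl)cc1
Why: Williamson etherification of the alkoxide at low temperature in an aprotic medium should outrun Payne migration of the epoxide, so C7 and C8 stay as set.

Step 6
Reactants: 10 (2R)-2-[(1S)-1-[(4-methoxybenzyl)oxy]prop-2-yn-1-yl]oxirane; 11 triethyl phosphonoacetate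
Product: 13 diethyl {(5R)-5-[(1S)-1-[(4-methoxybenzyl)oxy]prop-2-yn-1-yl]-2-oxooxolan-3-yl}phosphonate, via hydroxy phosphonoester 12 (not isolated)
Conditions: NaH (1.1 equiv), toluene, 0 °C → 110 °C
Reagents that add atoms: none
Why: The phosphonoacetate carbanion opens the epoxide at the terminal carbon C9 (SN2, C8 untouched) and the C8 alkoxide of 12 closes the γ-lactone on the ester, a known route to α-phosphono-γ-butyrolactones that creates the temporary ring holding O8 and C14.

Step 7
Reactants: 13 diethyl {(5R)-5-[(1S)-1-[(4-methoxybenzyl)oxy]prop-2-yn-1-yl]-2-oxooxolan-3-yl}phosphonate; 7 ethyl (2E)-4-[(4-methoxybenzyl)oxy]-2-(3-oxopropyl)but-2-enoate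
Product: 14 (E)-alkylidene lactone ester (C1=C10 formed)
Conditions: NaH (1.05 equiv), THF, 0 °C; then 7, 0 °C → rt
Reagents that add atoms: none
Why: Horner–Wadsworth–Emmons olefination of an α-phosphono-γ-butyrolactone should give mainly the E-alkylidene lactone (C2 trans to the lactone carbonyl C14, hence C9 cis to C2 as the target needs), the minor Z isomer being removed by chromatography.

Step 8
Reactants: 14 (E)-alkylidene lactone ester
Product: 15 (2E,6E,9R,10S)-3,7-bis(hydroxymethyl)-1,10-bis[(4-methoxybenzyl)oxy]dodeca-2,6-dien-11-yn-9-ol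
Conditions: iBu2AlH (7 equiv), CH2Cl2, −78 → 0 °C; aq. Rochelle salt
Reagents that add atoms: none
Why: 1,2-Reduction of the conjugated lactone and ester by the aluminium hydride opens the temporary ring to the C8 and C14 hydroxyls and turns C15 into its hydroxymethyl group without touching alkene geometry or stereocenters.

Step 9
Reactants: 15 (2E,6E,9R,10S)-3,7-bis(hydroxymethyl)-1,10-bis[(4-methoxybenzyl)oxy]dodeca-2,6-dien-11-yn-9-ol
Product: 16 O14,O15-bis(tert-butyldiphenylsilyl) ether of 15
Conditions: TBDPSCl (2.2 equiv), imidazole, CH2Cl2, 0 °C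
Reagents that add atoms: tert-butyl(chloro)diphenylsilane, CC(C)(C)[Si](Cl)(c1ccccc1)c1ccccc1
Why: The bulky silyl chloride should react only at the two primary allylic hydroxyls and leave the hindered secondary C8 hydroxyl free (steric selectivity of silylation).

Step 10
Reactants: 16 O14,O15-bis(tert-butyldiphenylsilyl) ether of 15
Product: 17 O8-tert-butyldimethylsilyl ether of 16
Conditions: TBSOTf (1.3 equiv), 2,6-lutidine, CH2Cl2, −78 → 0 °C
Reagents that add atoms: tert-butyldimethylsilyl trifluoromethanesulfonate, CC(C)(C)[Si](C)(C)OS(=O)(=O)C(F)(F)F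
Why: Silyl triflate silylation protects the secondary C8 hydroxyl as an ether that is a poor leaving group next to the later organometallic centre and is more acid-labile than the primary silyl ethers.

Step 11
Reactants: 17 O8-tert-butyldimethylsilyl ether of 16
Product: 18 (2E,6E,9R,10S)-9-[(tert-butyldimethylsilyl)oxy]-3,7-bis{[(tert-butyldiphenylsilyl)oxy]methyl}dodeca-2,6-dien-11-yne-1,10-diol
Conditions: DDQ (2.4 equiv), CH2Cl2/pH 7 buffer (10:1), 0 °C
Reagents that add atoms: none
Why: Oxidative cleavage of both 4-methoxybenzyl ethers by DDQ frees O6 and O7 at once under buffered conditions that leave the silyl ethers, alkenes and alkyne alone.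

Step 12
Reactants: 18 (2E,6E,9R,10S)-9-[(tert-butyldimethylsilyl)oxy]-3,7-bis{[(tert-butyldiphenylsilyl)oxy]methyl}dodeca-2,6-dien-11-yne-1,10-diol
Product: 19 (2E,6E,9R,10S)-9-[(tert-butyldimethylsilyl)oxy]-3,7-bis{[(tert-butyldiphenylsilyl)oxy]methyl}-10-hydroxydodeca-2,6-dien-11-ynal
Conditions: TEMPO (10 mol %), PhI(OAc)2 (1.1 equiv), CH2Cl2, rt
Reagents that add atoms: none
Why: Oxoammonium (TEMPO) oxidation is selective for the primary allylic alcohol over the secondary propargylic one and should give the enal without isomerising the trisubstituted double bond.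

Step 13
Reactants: 19 (2E,6E,9R,10S)-9-[(tert-butyldimethylsilyl)oxy]-3,7-bis{[(tert-butyldiphenylsilyl)oxy]methyl}-10-hydroxydodeca-2,6-dien-11-ynal
Product: 20 O7-methanesulfonate of 19
Conditions: MsCl (1.2 equiv), Et3N, CH2Cl2, −78 °C
Reagents that add atoms: methanesulfonyl chloride, CS(Cl)(=O)=O
Why: O-Sulfonylation of the only free hydroxyl gives the propargylic mesylate with retention at C7, the enal being inert under these conditions.

Step 14
Reactants: 20 O7-methanesulfonate of 19
Product: 22 (6R,7S,8R)-8-[(tert-butyldimethylsilyl)oxy]-14,15-bis[(tert-butyldiphenylsilyl)oxy]-12-norgermacra-1(10),4-dien-11(13)-yn-6-ol, via allenylzinc 21 (not isolated)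
Conditions: Pd(OAc)2 (5 mol %), PPh3 (5 mol %), Et2Zn (3 equiv), THF, −20 → 0 °C, slow addition of 20 (final 2 mM); aq. NH4Cl
Reagents that add atoms: none
Why: In this palladium-catalysed umpolung propargylation, anti SN2′ oxidative addition of zerovalent palladium, transmetalation to zinc and syn SE2′ addition of allenylzinc 21 to the enal through a six-membered cyclic transition state should close the ten-membered ring with overall inversion at C7 (chirality transfer from the mesylate) and with O6 anti to C8, the two ring-cis alkenes holding the chain ends together and high dilution suppressing oligomers.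

Step 15
Reactants: 22 (6R,7S,8R)-8-[(tert-butyldimethylsilyl)oxy]-14,15-bis[(tert-butyldiphenylsilyl)oxy]-12-norgermacra-1(10),4-dien-11(13)-yn-6-ol
Product: 23 (6R,7S,8R)-8-[(tert-butyldimethylsilyl)oxy]-14,15-bis[(tert-butyldiphenylsilyl)oxy]germacra-1(10),4,11(13)-trien-12,6-olide
Conditions: PdCl2 (5 mol %), SnCl2 (5 mol %), PPh3 (10 mol %), CO (7 atm), MeCN, 75 °C
Reagents that add atoms: carbon monoxide, [C-]#[O+]
Why: The free C6 hydroxyl, CO and the divalent palladium catalyst should give an alkoxycarbonylpalladium species (O6–C12(=O)–Pd) that adds syn across the C11≡C13 triple bond, so that the new C11–C12 bond closes the lactone and palladium ends on C13, and protonolysis of the vinyl–palladium bond by the HCl released earlier gives the C13 methylene and returns the catalyst. The closest known reaction type is the palladium-catalysed cyclocarbonylation of but-3-yn-1-ols, trans-2-ethynylcycloalkanols included, to α-methylene-γ-butyrolactones by this acyl-insertion pathway. The five-membered ring is closed in the 5-exo-dig mode, the tether delivering C12 to the internal alkyne carbon C11 and not to C13 (6-endo). No stereocenter is created: the trans ring fusion is preset by the anti C6/C7 relation from step 14, and syn insertion followed by protonolysis with retention leaves only hydrogen on C13. The step needs chemoselectivity for the alkyne over the two trisubstituted alkenes and for O6 over the other oxygens, which is secured because only the terminal alkyne sits within reach of a free hydroxyl while O8, O14 and O15 are silylated. In one operation it adds C12 and forms the lactone ring and the exocyclic methylene with no later oxidation-state change.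

Step 16
Reactants: 23 (6R,7S,8R)-8-[(tert-butyldimethylsilyl)oxy]-14,15-bis[(tert-butyldiphenylsilyl)oxy]germacra-1(10),4,11(13)-trien-12,6-olide
Product: 24 (6R,7R,8R)-14,15-bis[(tert-butyldiphenylsilyl)oxy]-8-hydroxygermacra-1(10),4,11(13)-trien-12,6-olide
Conditions: camphorsulfonic acid (0.2 equiv), MeOH/CH2Cl2 (1:1), 0 °C → rt
Reagents that add atoms: none
Why: Acid-catalysed methanolysis should cleave the tert-butyldimethylsilyl ether much faster than the acid-stable tert-butyldiphenylsilyl ethers, and the non-basic medium spares the α-methylene lactone.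

Step 17
Reactants: 24 (6R,7R,8R)-14,15-bis[(tert-butyldiphenylsilyl)oxy]-8-hydroxygermacra-1(10),4,11(13)-trien-12,6-olide
Product: 25 (6R,7R,8R)-14,15-bis[(tert-butyldiphenylsilyl)oxy]-8-(3-methylbutanoyloxy)germacra-1(10),4,11(13)-trien-12,6-olide
Conditions: 3-methylbutanoyl chloride (1.5 equiv), pyridine, DMAP (cat.), CH2Cl2, 0 °C
Reagents that add atoms: 3-methylbutanoyl chloride, CC(C)CC(=O)Cl
Why: Nucleophile-catalysed acylation of the only free hydroxyl installs the C8 ester with retention at C8 under conditions the Michael-acceptor lactone tolerates.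

Step 18
Reactants: 25 (6R,7R,8R)-14,15-bis[(tert-butyldiphenylsilyl)oxy]-8-(3-methylbutanoyloxy)germacra-1(10),4,11(13)-trien-12,6-olide
Product: 26 (6R,7R,8R)-14,15-dihydroxy-8-(3-methylbutanoyloxy)germacra-1(10),4,11(13)-trien-12,6-olide (CNP0199826.1)
Conditions: HF·pyridine (excess), THF/pyridine, 0 °C → rt
Reagents that add atoms: none
Why: Fluoride-driven cleavage of the two primary silyl ethers under buffered acidic conditions should free the C14 and C15 hydroxyls without ester migration or conjugate addition to the α-methylene lactone.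

**Compound list**

1 | ethyl (triphenylphosphoranylidene)acetate | CCOC(=O)C=P(c1ccccc1)(c1ccccc1)c1ccccc1 | starting material
2 | 2-(2-iodoethyl)-1,3-dioxolane | ICCC1OCCO1 | starting material
3 | [4-(1,3-dioxolan-2-yl)-1-ethoxy-1-oxobutan-2-yl]triphenylphosphonium iodide | CCOC(=O)C(CCC1OCCO1)[P+](c1ccccc1)(c1ccccc1)c1ccccc1.[I-] | intermediate
4 | ethyl 4-(1,3-dioxolan-2-yl)-2-(triphenylphosphoranylidene)butanoate | CCOC(=O)C(CCC1OCCO1)=P(c1ccccc1)(c1ccccc1)c1ccccc1 | intermediate
5 | 2-[(4-methoxybenzyl)oxy]acetaldehyde | O=CCOCc1ccc(OC)cc1 | starting material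
6 | ethyl (2E)-2-[2-(1,3-dioxolan-2-yl)ethyl]-4-[(4-methoxybenzyl)oxy]but-2-enoate | CCOC(=O)/C(CCC1OCCO1)=C/COCc1ccc(OC)cc1 | intermediate
7 | ethyl (2E)-4-[(4-methoxybenzyl)oxy]-2-(3-oxopropyl)but-2-enoate | CCOC(=O)/C(CCC=O)=C/COCc1ccc(OC)cc1 | intermediate
8 | (±)-pent-1-en-4-yn-3-ol | C#CC(O)C=C | starting material
9 | (1S)-1-[(2R)-oxiran-2-yl]prop-2-yn-1-ol | C#C[C@H](O)[C@H]1CO1 | intermediate
10 | (2R)-2-[(1S)-1-[(4-methoxybenzyl)oxy]prop-2-yn-1-yl]oxirane | C#C[C@H](OCc1ccc(OC)cc1)[C@H]1CO1 | intermediate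
11 | triethyl phosphonoacetate | CCOC(=O)CP(=O)(OCC)OCC | starting material
12 | ethyl (4R,5S)-2-(diethoxyphosphoryl)-4-hydroxy-5-[(4-methoxybenzyl)oxy]hept-6-ynoate (C2 epimers, present as sodium alkoxide) | C#C[C@H](OCc1ccc(OC)cc1)[C@H](O)CC(C(=O)OCC)P(=O)(OCC)OCC | intermediate
13 | diethyl {(5R)-5-[(1S)-1-[(4-methoxybenzyl)oxy]prop-2-yn-1-yl]-2-oxooxolan-3-yl}phosphonate (C3 epimers) | C#C[C@H](OCc1ccc(OC)cc1)[C@H]1CC(P(=O)(OCC)OCC)C(=O)O1 | intermediate
14 | ethyl (2E)-4-[(4-methoxybenzyl)oxy]-2-[(3E)-3-{(5R)-5-[(1S)-1-[(4-methoxybenzyl)oxy]prop-2-yn-1-yl]-2-oxooxolan-3-ylidene}propyl]but-2-enoate | C#C[C@H](OCc1ccc(OC)cc1)[C@H]1C/C(=C\CC/C(C(=O)OCC)=C\COCc2ccc(OC)cc2)C(=O)O1 | intermediate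
15 | (2E,6E,9R,10S)-3,7-bis(hydroxymethyl)-1,10-bis[(4-methoxybenzyl)oxy]dodeca-2,6-dien-11-yn-9-ol | C#C[C@H](OCc1ccc(OC)cc1)[C@H](O)C/C(CO)=C\CC/C(CO)=C\COCc1ccc(OC)cc1 | intermediate
16 | (2E,6E,9R,10S)-3,7-bis{[(tert-butyldiphenylsilyl)oxy]methyl}-1,10-bis[(4-methoxybenzyl)oxy]dodeca-2,6-dien-11-yn-9-ol | C#C[C@H](OCc1ccc(OC)cc1)[C@H](O)C/C(CO[Si](c1ccccc1)(c1ccccc1)C(C)(C)C)=C\CC/C(CO[Si](c1ccccc1)(c1ccccc1)C(C)(C)C)=C\COCc1ccc(OC)cc1 | intermediate
17 | (2E,6E,9R,10S)-9-[(tert-butyldimethylsilyl)oxy]-3,7-bis{[(tert-butyldiphenylsilyl)oxy]methyl}-1,10-bis[(4-methoxybenzyl)oxy]dodeca-2,6-dien-11-yne | C#C[C@H](OCc1ccc(OC)cc1)[C@H](O[Si](C)(C)C(C)(C)C)C/C(CO[Si](c1ccccc1)(c1ccccc1)C(C)(C)C)=C\CC/C(CO[Si](c1ccccc1)(c1ccccc1)C(C)(C)C)=C\COCc1ccc(OC)cc1 | intermediate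
18 | (2E,6E,9R,10S)-9-[(tert-butyldimethylsilyl)oxy]-3,7-bis{[(tert-butyldiphenylsilyl)oxy]methyl}dodeca-2,6-dien-11-yne-1,10-diol | C#C[C@H](O)[C@H](O[Si](C)(C)C(C)(C)C)C/C(CO[Si](c1ccccc1)(c1ccccc1)C(C)(C)C)=C\CC/C(CO[Si](c1ccccc1)(c1ccccc1)C(C)(C)C)=C\CO | intermediate
19 | (2E,6E,9R,10S)-9-[(tert-butyldimethylsilyl)oxy]-3,7-bis{[(tert-butyldiphenylsilyl)oxy]methyl}-10-hydroxydodeca-2,6-dien-11-ynal | C#C[C@H](O)[C@H](O[Si](C)(C)C(C)(C)C)C/C(CO[Si](c1ccccc1)(c1ccccc1)C(C)(C)C)=C\CC/C(CO[Si](c1ccccc1)(c1ccccc1)C(C)(C)C)=C\C=O | intermediate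
20 | O7-methanesulfonate of 19, (7S,8R) in germacrane locants | C#C[C@H](OS(C)(=O)=O)[C@H](O[Si](C)(C)C(C)(C)C)C/C(CO[Si](c1ccccc1)(c1ccccc1)C(C)(C)C)=C\CC/C(CO[Si](c1ccccc1)(c1ccccc1)C(C)(C)C)=C\C=O | intermediate
21 | ethyl(allenyl)zinc from 20: zinc on C13, C13=C11=C7 allene, zinc anti to the departed C7–O bond (allene axis not encoded in the SMILES), (8R) | CC[Zn]C=C=C[C@H](O[Si](C)(C)C(C)(C)C)C/C(CO[Si](c1ccccc1)(c1ccccc1)C(C)(C)C)=C\CC/C(CO[Si](c1ccccc1)(c1ccccc1)C(C)(C)C)=C\C=O | intermediate
22 | (6R,7S,8R)-8-[(tert-butyldimethylsilyl)oxy]-14,15-bis[(tert-butyldiphenylsilyl)oxy]-12-norgermacra-1(10),4-dien-11(13)-yn-6-ol (6α-OH, 7β-ethynyl, 8β-OSi) | C#C[C@H]1[C@H](O)/C=C(/CO[Si](c2ccccc2)(c2ccccc2)C(C)(C)C)CC/C=C(/CO[Si](c2ccccc2)(c2ccccc2)C(C)(C)C)C[C@H]1O[Si](C)(C)C(C)(C)C | intermediate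
23 | (6R,7S,8R)-8-[(tert-butyldimethylsilyl)oxy]-14,15-bis[(tert-butyldiphenylsilyl)oxy]germacra-1(10),4,11(13)-trien-12,6-olide (trans-fused) | C=C1[C@H]2[C@H](OC1=O)/C=C(/CO[Si](c3ccccc3)(c3ccccc3)C(C)(C)C)CC/C=C(/CO[Si](c3ccccc3)(c3ccccc3)C(C)(C)C)C[C@H]2O[Si](C)(C)C(C)(C)C | intermediate
24 | (6R,7R,8R)-14,15-bis[(tert-butyldiphenylsilyl)oxy]-8-hydroxygermacra-1(10),4,11(13)-trien-12,6-olide | C=C1[C@H]2[C@H](OC1=O)/C=C(/CO[Si](c3ccccc3)(c3ccccc3)C(C)(C)C)CC/C=C(/CO[Si](c3ccccc3)(c3ccccc3)C(C)(C)C)C[C@H]2O | intermediate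
25 | (6R,7R,8R)-14,15-bis[(tert-butyldiphenylsilyl)oxy]-8-(3-methylbutanoyloxy)germacra-1(10),4,11(13)-trien-12,6-olide | C=C1[C@H]2[C@H](OC1=O)/C=C(/CO[Si](c3ccccc3)(c3ccccc3)C(C)(C)C)CC/C=C(/CO[Si](c3ccccc3)(c3ccccc3)C(C)(C)C)C[C@H]2OC(=O)CC(C)C | intermediate
26 | (6R,7R,8R)-14,15-dihydroxy-8-(3-methylbutanoyloxy)germacra-1(10),4,11(13)-trien-12,6-olide (CNP0199826.1) | C=C1[C@H]2[C@H](OC1=O)/C=C(/CO)CC/C=C(/CO)C[C@H]2OC(=O)CC(C)C | target

**Step count**

Total: 18 steps. Longest linear sequence: 15 steps (steps 4–6 or 1–3, then 7–18).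

**Steps most likely to fail**

Step 14 (ring closure at C6–C7). Oligomerisation may compete with ring closure. The allenylzinc may lose its configuration before it cyclises, the C8 silyloxy group may be eliminated from the propargylic zinc tautomer, or an ethyl group may be transferred to the enal. The fallback sets out from mesylate 20. LiBr in THF would give the propargylic bromide F1, and slow addition of F1 to excess CrCl2 in THF at high dilution would form the allenylchromium dichloride F2, which adds to the C6 aldehyde in a Nozaki–Hiyama-type propargylation and comes back to the route at 22. In this variant the C7 configuration is no longer relayed from the precursor. C6 and C7 would be set in the cyclic transition state (anti) under the influence of C8, so 22 may have to be separated from diastereomers.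

Step 15 (key cyclocarbonylation). The alkoxycarbonyl–palladium species may form slowly at the hindered allylic hydroxyl. Acid released in the cycle may remove the C8 silyl group and open a competing lactonisation onto O8, or the alkyne may be hydrochlorinated or oligomerised. The fallback sets out from 22. PhSeC(O)Cl and pyridine would give the Se-phenyl selenocarbonate F3, and Bu3SnH with AIBN (slow addition, benzene, 80 °C) would generate the alkoxycarbonyl radical on O6. Its 5-exo-dig attack on C11 closes the same C11–C12 bond, and hydrogen transfer to the C13 vinyl radical comes back to the route at 23.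

Step 6 (epoxide opening and lactonisation). The weakly nucleophilic phosphonoacetate anion may open the α-branched epoxide too slowly, and at the temperature needed the propargylic ether may isomerise to an allenyl ether. The fallback sets out from epoxide 10. The dianion of diethylphosphonoacetic acid (LDA, THF, −78 → 0 °C, with one further equivalent of base for the alkyne C–H) is a far stronger nucleophile and would open the epoxide at C9 to the γ-hydroxy acid F4. Carbodiimide-mediated lactonisation of F4 (EDC·HCl, DMAP) comes back to the route at 13.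

**Further compounds**

F1 | step 14 | (7R,8R)-7-bromo analogue of 20 (propargylic bromide, germacrane locants) | C#C[C@@H](Br)[C@H](O[Si](C)(C)C(C)(C)C)C/C(CO[Si](c1ccccc1)(c1ccccc1)C(C)(C)C)=C\CC/C(CO[Si](c1ccccc1)(c1ccccc1)C(C)(C)C)=C\C=O
F2 | step 14 | allenylchromium dichloride from F1 (chromium on C13, allene axis not defined), (8R) | Cl[Cr](Cl)C=C=C[C@H](O[Si](C)(C)C(C)(C)C)C/C(CO[Si](c1ccccc1)(c1ccccc1)C(C)(C)C)=C\CC/C(CO[Si](c1ccccc1)(c1ccccc1)C(C)(C)C)=C\C=O
F3 | step 15 | O6-(phenylselanylcarbonyl) derivative of 22 (Se-phenyl selenocarbonate) | C#C[C@H]1[C@H](OC(=O)[Se]c2ccccc2)/C=C(/CO[Si](c2ccccc2)(c2ccccc2)C(C)(C)C)CC/C=C(/CO[Si](c2ccccc2)(c2ccccc2)C(C)(C)C)C[C@H]1O[Si](C)(C)C(C)(C)C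
F4 | step 6 | (4R,5S)-2-(diethoxyphosphoryl)-4-hydroxy-5-[(4-methoxybenzyl)oxy]hept-6-ynoic acid (C2 epimers) | C#C[C@H](OCc1ccc(OC)cc1)[C@H](O)CC(C(=O)O)P(=O)(OCC)OCC
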